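The flavanone is cut across ring C at O1–C2 and C3–C4. Atoms O1, C8a, C4a and C4 then belong to a ring A ortho-quinone methide and C2–C3 to a ring B styrene; the C4 carbonyl is added afterwards by benzylic oxidation. A single catalyst-controlled oxa-[4+2] cycloaddition thus closes the pyran ring, forms both skeletal bonds and sets the only stereocenter, C2, as S. The partners are a 4-O-silylated 2,4-dihydroxybenzyl alcohol and 3-bromo-5-iodo-4-methoxystyrene, whose iodide and bromide later receive the hydroxylated and the plain prenyl chain by Heck and Stille coupling.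

Key step: step 6

Remark on the chemistry: the ring A phenol is carried as a triisopropylsilyl ether. Its bulk shields the two ring A positions ortho to it (C6 and C8 of the flavan) from Friedel–Crafts attack by the quinone methide, it resists silyl transfer under the strong acid, and it survives the borohydride and Heck media. Which antipode of the chiral acid gives the 2S flavan cannot be predicted; it is to be assigned on the first run, for which the bromine and iodine of the cycloadduct allow an anomalous-dispersion X-ray analysis. The target SMILES corresponds to the (2S)-flavanone, and every intermediate below is drawn with that configuration.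

Step 1
Reactants: 1 2,4-dihydroxybenzaldehyde
Product: 2 2-hydroxy-4-(triisopropylsilyloxy)benzaldehyde
Conditions: TIPSCl (1.05 equiv), imidazole, CH2Cl2, 0 °C
Reagents that add atoms: triisopropylsilyl chloride, CC(C)[Si](Cl)(C(C)C)C(C)C
Why: Silyl ether formation should be selective for the 4-hydroxyl, which is the more acidic and unhindered phenol, whereas the 2-hydroxyl is held in a hydrogen bond to the aldehyde.

Step 2
Reactants: 2 2-hydroxy-4-(triisopropylsilyloxy)benzaldehyde
Product: 3 2-(hydroxymethyl)-5-(triisopropylsilyloxy)phenol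
Conditions: NaBH4, THF/EtOH, 0 °C; neutral aqueous work-up
Reagents that add atoms: none
Why: Borohydride reduction of the aldehyde should give the benzylic alcohol while the hindered aryl silyl ether survives, and the short reaction at 0 °C with a neutral work-up avoids premature quinone methide formation.

Step 3
Reactants: 4 3-bromo-4-hydroxybenzaldehyde
Product: 5 3-bromo-4-hydroxy-5-iodobenzaldehyde
Conditions: NIS, TsOH (cat.), MeCN, rt
Reagents that add atoms: N-iodosuccinimide, O=C1CCC(=O)N1I
Why: Electrophilic aromatic iodination is directed by the phenol to its only free ortho position, C5, since the para position carries the formyl group.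

Step 4
Reactants: 5 3-bromo-4-hydroxy-5-iodobenzaldehyde
Product: 6 3-bromo-5-iodo-4-methoxybenzaldehyde
Conditions: MeI, K2CO3, DMF, rt
Reagents that add atoms: iodomethane, CI
Why: Williamson O-methylation of the acidic 2,6-dihalophenol should proceed readily with carbonate as base.

Step 5
Reactants: 6 3-bromo-5-iodo-4-methoxybenzaldehyde
Product: 7 1-bromo-3-iodo-2-methoxy-5-vinylbenzene
Conditions: Ph3PCH3Br, KOtBu, THF, 0 °C to rt
Reagents that add atoms: methyltriphenylphosphonium bromide, C[P+](c1ccccc1)(c1ccccc1)c1ccccc1.[Br-]
Why: Wittig methylenation of the non-enolisable aldehyde with the preformed ylide should give the styrene, and an alkoxide base in place of butyllithium avoids halogen–metal exchange at the aryl iodide.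

Step 6
Reactants: 3 2-(hydroxymethyl)-5-(triisopropylsilyloxy)phenol; 7 1-bromo-3-iodo-2-methoxy-5-vinylbenzene
Product: 9 (2S)-2-(3-bromo-5-iodo-4-methoxyphenyl)-7-(triisopropylsilyloxy)chroman, via ortho-quinone methide 8 (not isolated)
Conditions: BINOL-derived imidodiphosphorimidate (IDPi) acid with N-triflyl groups (5 mol %), 5 Å molecular sieves, CH2Cl2, −20 °C, slow addition of 3 (1.5 equiv) to 7
Reagents that add atoms: none
Why: Proposed new method: the confined acid protonates the benzylic hydroxyl of 3 and expels water to give ortho-quinone methide 8, held by hydrogen bonding to the chiral anion, whereupon the CH2 terminus of styrene 7 attacks the methide carbon (C3–C4) and the developing C2 benzylic cation is captured by the ring A oxygen (O1–C2) in an asynchronous inverse-electron-demand oxa-[4+2] cycloaddition. The closest known reaction type is the chiral phosphoric acid catalysed [4+2] cycloaddition of in situ ortho-quinone methides with hydroxystyrenes and enol ethers, together with the racemic acid-promoted or thermal addition of styrenes to ortho-quinone methides. Ring C, the six-membered pyran, is closed by the cycloaddition itself, O1–C2 being the ring-closing bond that follows C3–C4. The only new stereocenter, C2, is under catalyst control: the chiral anion pocket exposes one enantioface of the styrene to bound 8, and the catalyst antipode that delivers 2S is used. The step needs regioselectivity, secured by the polarity match between the nucleophilic styrene terminus and the electrophilic methide carbon, chemoselectivity against Friedel–Crafts oligomerisation, secured by the bulky silyl ether, the slow addition of 3 and the para silyloxy donor that stabilises 8, and enantioselectivity, which is the unproven element. The electron-poor ring B should also keep the C2–O1 bond of 9 from ionising again, so the product should not racemise in the acid.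

Step 7
Reactants: 9 (2S)-2-(3-bromo-5-iodo-4-methoxyphenyl)-7-(triisopropylsilyloxy)chroman; 10 2-methylbut-3-en-2-ol
Product: 11 (E)-4-{3-bromo-2-methoxy-5-[(2S)-7-(triisopropylsilyloxy)chroman-2-yl]phenyl}-2-methylbut-3-en-2-ol
Conditions: Pd(OAc)2 (5 mol %), Bu4NCl, NaHCO3, 10 (3 equiv), DMF, 50 °C
Reagents that add atoms: none
Why: In this ligand-free Mizoroki–Heck reaction oxidative addition should be selective for the C–I bond over C–Br at 50 °C, the aryl group adds to the terminal alkene carbon and β-hydride elimination can only come from the benzylic CH2, which gives the (E)-styrenyl tertiary allylic alcohol; the flavan stereocenter has no acidic hydrogen and is not endangered by the base.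

Step 8
Reactants: 11 (E)-4-{3-bromo-2-methoxy-5-[(2S)-7-(triisopropylsilyloxy)chroman-2-yl]phenyl}-2-methylbut-3-en-2-ol
Product: 13 (2S)-2-[3-bromo-5-((E)-3-hydroxy-3-methylbut-1-enyl)-4-methoxyphenyl]-7-(triisopropylsilyloxy)chroman-4-one, via flavan-4-ol 12 (not isolated)
Conditions: DDQ (2.3 equiv), CH2Cl2/aq NaH2PO4–Na2HPO4 buffer (pH 7), 0 °C to rt
Reagents that add atoms: water, O
Why: In this DDQ benzylic oxidation of an alkoxyarene, hydride is abstracted from C4, which is activated by the para 7-silyloxy and ortho O1 oxygens, water traps the cation and the electron-rich benzylic alcohol 12 is oxidised on to the ketone by the second equivalent; the step is placed before prenylation so that no doubly activated prenyl CH2 competes as a hydride donor, and C2 is not touched.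

Step 9
Reactants: 13 (2S)-2-[3-bromo-5-((E)-3-hydroxy-3-methylbut-1-enyl)-4-methoxyphenyl]-7-(triisopropylsilyloxy)chroman-4-one; 14 tributyl(3-methylbut-2-enyl)stannane
Product: 15 (2S)-2-[3-((E)-3-hydroxy-3-methylbut-1-enyl)-4-methoxy-5-(3-methylbut-2-enyl)phenyl]-7-(triisopropylsilyloxy)chroman-4-one
Conditions: Pd(PPh3)4 (5 mol %), 14 (1.5 equiv), toluene, 100 °C
Reagents that add atoms: none
Why: Migita–Kosugi–Stille coupling of the remaining aryl bromide runs without base, so the flavanone should not be enolised and opened, and reductive elimination from the aryl(allyl)palladium intermediate at its less hindered terminus should give the linear prenyl group.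

Step 10
Reactants: 15 (2S)-2-[3-((E)-3-hydroxy-3-methylbut-1-enyl)-4-methoxy-5-(3-methylbut-2-enyl)phenyl]-7-(triisopropylsilyloxy)chroman-4-one
Product: 16 (2S)-7-hydroxy-2-[3-((E)-3-hydroxy-3-methylbut-1-enyl)-4-methoxy-5-(3-methylbut-2-enyl)phenyl]chroman-4-one
Conditions: TBAF, AcOH (1:1), THF, 0 °C
Reagents that add atoms: none
Why: Fluoride-mediated desilylation of the aryl silyl ether is fast, and the acetic acid buffer keeps the medium from becoming basic, so the flavanone should not open to the chalcone and racemise, nor should the tertiary allylic alcohol ionise.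

Compound list
1 | 2,4-dihydroxybenzaldehyde | O=Cc1ccc(O)cc1O | starting material
2 | 2-hydroxy-4-(triisopropylsilyloxy)benzaldehyde | O=Cc1ccc(O[Si](C(C)C)(C(C)C)C(C)C)cc1O | intermediate
3 | 2-(hydroxymethyl)-5-(triisopropylsilyloxy)phenol | OCc1ccc(O[Si](C(C)C)(C(C)C)C(C)C)cc1O | intermediate
4 | 3-bromo-4-hydroxybenzaldehyde | O=Cc1ccc(O)c(Br)c1 | starting material
5 | 3-bromo-4-hydroxy-5-iodobenzaldehyde | O=Cc1cc(I)c(O)c(Br)c1 | intermediate
6 | 3-bromo-5-iodo-4-methoxybenzaldehyde | COc1c(I)cc(C=O)cc1Br | intermediate
7 | 1-bromo-3-iodo-2-methoxy-5-vinylbenzene | C=Cc1cc(Br)c(OC)c(I)c1 | intermediate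
8 | 6-methylidene-3-(triisopropylsilyloxy)cyclohexa-2,4-dien-1-one (ortho-quinone methide) | C=C1C=CC(O[Si](C(C)C)(C(C)C)C(C)C)=CC1=O | intermediate
9 | (2S)-2-(3-bromo-5-iodo-4-methoxyphenyl)-7-(triisopropylsilyloxy)chroman | COc1c(I)cc([C@@H]2CCc3ccc(O[Si](C(C)C)(C(C)C)C(C)C)cc3O2)cc1Br | intermediate
10 | 2-methylbut-3-en-2-ol | CC(C)(O)C=C | starting material
11 | (E)-4-{3-bromo-2-methoxy-5-[(2S)-7-(triisopropylsilyloxy)chroman-2-yl]phenyl}-2-methylbut-3-en-2-ol | COc1c(/C=C/C(C)(C)O)cc([C@@H]2CCc3ccc(O[Si](C(C)C)(C(C)C)C(C)C)cc3O2)cc1Br | intermediate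
12 | (2S)-2-[3-bromo-5-((E)-3-hydroxy-3-methylbut-1-enyl)-4-methoxyphenyl]-7-(triisopropylsilyloxy)chroman-4-ol (both C4 epimers) | COc1c(/C=C/C(C)(C)O)cc([C@@H]2CC(O)c3ccc(O[Si](C(C)C)(C(C)C)C(C)C)cc3O2)cc1Br | intermediate
13 | (2S)-2-[3-bromo-5-((E)-3-hydroxy-3-methylbut-1-enyl)-4-methoxyphenyl]-7-(triisopropylsilyloxy)chroman-4-one | COc1c(/C=C/C(C)(C)O)cc([C@@H]2CC(=O)c3ccc(O[Si](C(C)C)(C(C)C)C(C)C)cc3O2)cc1Br | intermediate
14 | tributyl(3-methylbut-2-enyl)stannane | CCCC[Sn](CCCC)(CCCC)CC=C(C)C | starting material
15 | (2S)-2-[3-((E)-3-hydroxy-3-methylbut-1-enyl)-4-methoxy-5-(3-methylbut-2-enyl)phenyl]-7-(triisopropylsilyloxy)chroman-4-one | COc1c(/C=C/C(C)(C)O)cc([C@@H]2CC(=O)c3ccc(O[Si](C(C)C)(C(C)C)C(C)C)cc3O2)cc1CC=C(C)C | intermediate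
16 | (2S)-7-hydroxy-2-[3-((E)-3-hydroxy-3-methylbut-1-enyl)-4-methoxy-5-(3-methylbut-2-enyl)phenyl]chroman-4-one | COc1c(/C=C/C(C)(C)O)cc([C@@H]2CC(=O)c3ccc(O)cc3O2)cc1CC=C(C)C | target

Total step count: 10. Longest linear sequence: 8 steps (steps 3 to 10, from 3-bromo-4-hydroxybenzaldehyde).

Steps most likely to fail

Step 6. The enantioface of the weakly nucleophilic styrene may be poorly discriminated in the anion pocket. The cycloaddition may also be slow enough for the quinone methide to be consumed by Friedel–Crafts oligomerisation on ring A. Fallback with known chemistry, setting out from 3 and 7: the same cycloaddition is run without asymmetric induction, using an achiral acid such as diphenyl phosphate (10 mol %) in toluene at 60 °C with 7 in excess, or by thermolysis at 150–170 °C. This should give racemic 2-(3-bromo-5-iodo-4-methoxyphenyl)-7-(triisopropylsilyloxy)chroman F1. Preparative HPLC on a polysaccharide chiral stationary phase then separates the enantiomers; (2R)-2-(3-bromo-5-iodo-4-methoxyphenyl)-7-(triisopropylsilyloxy)chroman F2 is set aside and the 2S enantiomer is 9, where the route is rejoined.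

Step 8. The C4 cation may lose a proton to the flav-3-ene, which DDQ can oxidise further with loss of the C2 hydrogen, or the hydroquinone by-product may ionise the tertiary allylic alcohol. Fallback, setting out from 9, which has neither alkene nor alcohol and tolerates aqueous acetic acid: DDQ (2.5 equiv) in dioxane/aqueous AcOH at rt should pass through (2S)-2-(3-bromo-5-iodo-4-methoxyphenyl)-7-(triisopropylsilyloxy)chroman-4-ol F3 to (2S)-2-(3-bromo-5-iodo-4-methoxyphenyl)-7-(triisopropylsilyloxy)chroman-4-one F4. The hydroxylated chain is then attached at the iodide without base by Stille coupling (Pd(PPh3)4, CuI, DMF, 40 °C) with (E)-2-methyl-4-(tributylstannyl)but-3-en-2-ol F5. F5 is prepared from 2-methylbut-3-yn-2-ol and Bu3SnH with catalytic PdCl2(PPh3)2, the minor regioisomer being removed by chromatography. The coupling gives 13, where the route is rejoined.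

Step 9. Configuration at C2 may erode through ring opening and reclosure of the flavanone at 100 °C, oxidative addition at the hindered, electron-rich bromide may be slow, and the prenyl unit may transpose or its double bond may migrate. Fallback, setting out from 11: the Stille coupling with 14 (Pd(PPh3)4, DMF, 100 °C) is carried out on the flavan, whose stereocenter cannot open, giving (E)-4-{2-methoxy-3-(3-methylbut-2-enyl)-5-[(2S)-7-(triisopropylsilyloxy)chroman-2-yl]phenyl}-2-methylbut-3-en-2-ol F6. C4 is then oxidised in two controlled stages. DDQ (1.1 equiv) in CH2Cl2/pH 7 buffer at −10 °C, which accepts and limits the competition from the prenyl CH2, gives (2S)-2-[3-((E)-3-hydroxy-3-methylbut-1-enyl)-4-methoxy-5-(3-methylbut-2-enyl)phenyl]-7-(triisopropylsilyloxy)chroman-4-ol F7. MnO2 in CH2Cl2, selective for the activated benzylic alcohol, then gives 15, where the route is rejoined.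

Further compounds
F1 | step 6 | racemic 2-(3-bromo-5-iodo-4-methoxyphenyl)-7-(triisopropylsilyloxy)chroman | COc1c(I)cc(C2CCc3ccc(O[Si](C(C)C)(C(C)C)C(C)C)cc3O2)cc1Br
F2 | step 6 | (2R)-2-(3-bromo-5-iodo-4-methoxyphenyl)-7-(triisopropylsilyloxy)chroman | COc1c(I)cc([C@H]2CCc3ccc(O[Si](C(C)C)(C(C)C)C(C)C)cc3O2)cc1Br
F3 | step 8 | (2S)-2-(3-bromo-5-iodo-4-methoxyphenyl)-7-(triisopropylsilyloxy)chroman-4-ol (both C4 epimers) | COc1c(I)cc([C@@H]2CC(O)c3ccc(O[Si](C(C)C)(C(C)C)C(C)C)cc3O2)cc1Br
F4 | step 8 | (2S)-2-(3-bromo-5-iodo-4-methoxyphenyl)-7-(triisopropylsilyloxy)chroman-4-one | COc1c(I)cc([C@@H]2CC(=O)c3ccc(O[Si](C(C)C)(C(C)C)C(C)C)cc3O2)cc1Br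
F5 | step 8 | (E)-2-methyl-4-(tributylstannyl)but-3-en-2-ol | CCCC[Sn](CCCC)(CCCC)/C=C/C(C)(C)O
F6 | step 9 | (E)-4-{2-methoxy-3-(3-methylbut-2-enyl)-5-[(2S)-7-(triisopropylsilyloxy)chroman-2-yl]phenyl}-2-methylbut-3-en-2-ol | COc1c(/C=C/C(C)(C)O)cc([C@@H]2CCc3ccc(O[Si](C(C)C)(C(C)C)C(C)C)cc3O2)cc1CC=C(C)C
F7 | step 9 | (2S)-2-[3-((E)-3-hydroxy-3-methylbut-1-enyl)-4-methoxy-5-(3-methylbut-2-enyl)phenyl]-7-(triisopropylsilyloxy)chroman-4-ol (both C4 epimers) | COc1c(/C=C/C(C)(C)O)cc([C@@H]2CC(O)c3ccc(O[Si](C(C)C)(C(C)C)C(C)C)cc3O2)cc1CC=C(C)C
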